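The C19 chain is cut at the propargylic C6–C7 single bond, between the sp carbon C6 of the C5≡C6 triple bond and the first CH2 of the thirteen-carbon tether to furan C2. The key step exploits the acidity of the C6–H of hex-5-ynoic acid: two equivalents of base give a carboxylate–acetylide dianion in which the C1 carboxylate protects itself, and SN2 attack of C6 on the primary bromide carbon of 2-(13-bromotridecyl)furan forms the bond and, after acidification, delivers the target directly. The bromide arises in one step from 2-furyllithium and 1,13-dibromotridecane, so the acid- and oxidant-sensitive furan ring meets only basic reagents.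

Key step: step 2

Remark: the target is achiral (no stereocentre, no configured double bond), so no stereocontrol is required; 1,13-dibromotridecane is taken as a purchasable catalogue compound.

Step 1
Reactants: 1 furan; 2 1,13-dibromotridecane
Product: 4 2-(13-bromotridecyl)furan, via 2-furyllithium 3 (not isolated)
Conditions: 1 (1.1 equiv), n-BuLi (1.0 equiv), THF, −78 → 0 °C; then added to 2 (3 equiv), THF, −78 °C → rt
Reagents that add atoms: none
Why: Furan is lithiated selectively at C2 (α-lithiation next to oxygen) and the heteroaryllithium should undergo SN2 alkylation on a primary bromide, the threefold excess of 2 suppressing the second substitution.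

Step 2
Reactants: 5 hex-5-ynoic acid; 4 2-(13-bromotridecyl)furan
Product: 8 19-(furan-2-yl)nonadec-5-ynoic acid, via lithium 6-lithiohex-5-ynoate 6 (not isolated), via lithium 19-(furan-2-yl)nonadec-5-ynoate 7 (not isolated)
Conditions: 5 (1.3 equiv), n-BuLi (2.6 equiv), THF–HMPA (or DMPU), −78 → 0 °C; then 4 (1.0 equiv), 0 °C → rt; cold 1 M HCl to pH 3
Reagents that add atoms: none
Why: n-BuLi removes first the CO2H proton and then the C6–H (pKa ≈ 25) of 5 to give the carboxylate–acetylide 6, whose sp carbanion displaces bromide from the unbranched primary carbon of 4 in an SN2 step that forms the C6–C7 bond and gives carboxylate 7, which cold dilute acid protonates to 8. The closest known reaction type is the acetylide alkylation of dianions of ω-alkynoic acids with primary alkyl bromides in THF/HMPA. No ring is closed and no stereocentre is formed, so no stereocontrol is needed. The step needs C-alkylation at C6 over O-alkylation of the carboxylate and over E2, which the far higher nucleophilicity of the acetylide carbon and the unhindered primary bromide should secure. The α-CH2 of the carboxylate (C2) and the furan C5–H are much weaker acids than the alkyne and should stay untouched, because exactly two equivalents of n-BuLi per acid are consumed before 4 is added.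

Compound list
1 | furan | c1ccoc1 | starting material
2 | 1,13-dibromotridecane | BrCCCCCCCCCCCCCBr | starting material
3 | 2-furyllithium | [Li]c1ccco1 | intermediate
4 | 2-(13-bromotridecyl)furan | BrCCCCCCCCCCCCCc1ccco1 | intermediate
5 | hex-5-ynoic acid | OC(=O)CCCC#C | starting material
6 | lithium 6-lithiohex-5-ynoate | [Li+].[O-]C(=O)CCCC#C[Li] | intermediate
7 | lithium 19-(furan-2-yl)nonadec-5-ynoate | [Li+].[O-]C(=O)CCCC#CCCCCCCCCCCCCCc1ccco1 | intermediate
8 | 19-(furan-2-yl)nonadec-5-ynoic acid | O=C(O)CCCC#CCCCCCCCCCCCCCc1ccco1 | target

Total step count: 2. Longest linear sequence: 2 steps (1 → 4 → 8).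

Steps most likely to fail (the route has only two steps, so both are ranked):

First, step 2. The SN2 alkylation may stall because the dilithio salt is aggregated and poorly soluble, and O-alkylation of the carboxylate or E2 of the bromide may compete. The fallback sets out from bromide 4 and replaces the stoichiometric dianion by a catalytic sp3–sp cross-coupling. Bromide 4 and commercial methyl hex-5-ynoate (COC(=O)CCCC#C) are coupled under alkyl-Sonogashira conditions ([(π-allyl)PdCl]2, N-heterocyclic carbene ligand from 1,3-di(1-adamantyl)imidazolium chloride, CuI, Cs2CO3, DMF/Et2O, 45 °C), which should give methyl 19-(furan-2-yl)nonadec-5-ynoate F1. Saponification (LiOH, THF/H2O, rt; then cold 1 M HCl) comes back to the route at target 8.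

Second, step 1. Double substitution of the dibromide may compete, and the product may be hard to separate from the excess of 2. The fallback sets out from furan 1, lithiated to 3 as in step 1, and uses a desymmetrised C13 linker. Commercial 13-bromotridecan-1-ol (OCCCCCCCCCCCCCBr) is silylated (TBSCl, imidazole, DMF, rt) to tert-butyl[(13-bromotridecyl)oxy]dimethylsilane F2. Alkylation of 3 with F2 (THF, −78 °C → rt) should give tert-butyl{[13-(furan-2-yl)tridecyl]oxy}dimethylsilane F3. Desilylation (TBAF, THF, rt) should give 13-(furan-2-yl)tridecan-1-ol F4, and Appel bromination (CBr4, PPh3, CH2Cl2, 0 °C) comes back to the route at bromide 4.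

Further compounds
F1 | step 2 | methyl 19-(furan-2-yl)nonadec-5-ynoate | COC(=O)CCCC#CCCCCCCCCCCCCCc1ccco1
F2 | step 1 | tert-butyl[(13-bromotridecyl)oxy]dimethylsilane | CC(C)(C)[Si](C)(C)OCCCCCCCCCCCCCBr
F3 | step 1 | tert-butyl{[13-(furan-2-yl)tridecyl]oxy}dimethylsilane | CC(C)(C)[Si](C)(C)OCCCCCCCCCCCCCc1ccco1
F4 | step 1 | 13-(furan-2-yl)tridecan-1-ol | OCCCCCCCCCCCCCc1ccco1
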